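(The numbers in the tables come from a simulation for substances that don't exist.)

**Two clocks.** I started from a one-step world, where the fraction left of a reactant falls as exp(−t/τ) with a single time constant τ. This racemate needed one τ per hand, and I looked to their ratio, set beside the reading time, for the excess.

| setting | alder | birch | cedar | dawn | noon |
|---|---|---|---|---|---|
| left-handed substrate | 0.050 M | 0.050 M | 0.050 M | 0.050 M | 0.050 M |
| right-handed substrate | 0.050 M | 0.050 M | 0.050 M | 0.050 M | 0.050 M |
| gas | 5.3 mM (held) | 5.3 mM (held) | 5.3 mM (held) | 5.3 mM (held) | 5.3 mM (held) |
| catalyst | 130 µM | 200 µM | 90 µM | 90 µM | 90 µM |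
| added ligand | 0.27 mM | 0.27 mM | 0.14 mM | 0.27 mM | 0.27 mM |
| remark | run made earlier | run made earlier | run made earlier |  |  |
| time |  |  |  | 50 min | 200 min |

- alder (time / min: right-handed substrate / %, left-handed substrate / %, left-handed product / %): 2.50: 50.3, 45.0, 1.9; 4.00: 50.6, 43.7, 7.2; 6.00: 49.0, 41.0, 6.8; 8.00: 49.2, 35.7, 7.4; 12.0: 49.9, 31.4, 11.4; 20.0: 49.9, 20.4, 16.0; 30.0: 49.7, 9.5, 21.4
- birch (time / min: right-handed substrate / %, left-handed substrate / %, left-handed product / %): 4.00: 51.9, 41.5, 3.7; 8.00: 50.8, 34.4, 10.9; 12.0: 48.2, 26.0, 14.3; 15.0: 47.6, 20.6, 15.7; 20.0: 50.2, 14.2, 22.0; 25.0: 49.1, 10.3, 23.0; 30.0: 47.9, 3.9, 22.9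
- cedar (time / min: right-handed substrate / %, left-handed substrate / %, left-handed product / %): 2.50: 49.8, 46.6, 1.5; 5.00: 48.8, 42.6, 4.8; 8.00: 51.0, 38.5, 8.8; 15.0: 50.7, 29.1, 10.9; 30.0: 51.3, 14.2, 20.1

(each reading ± 1 percentage point)

- catalyst is single-handed; left-handed substrate and right-handed substrate are mirror images of each other, charged as a racemate, each of them at the stated concentration
- at the start none of the gas is in solution
- an excess is the difference of the two amounts in percent of their sum
- an excess is below zero if the other one leads

* the flask that ends with the higher excess of right-handed substrate over left-handed substrate among what is left of the two, or "neither" when 2 percentage points or less lies between them (dawn / noon / neither)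
* excess of right-handed substrate over left-handed substrate among what is left of the two at the end, dawn
* excess of right-handed substrate over left-handed substrate among what is left of the two at the end, noon

**Left clock.** I treated the late fall of the left-handed substrate as pseudo-first-order. Between 20.0 min and 30.0 min, the alder readings gave 13.1 min. Scaled inversely with catalyst, that predicts 8.51 min for birch, which read 7.74 min. Alder shares its added ligand with dawn and noon, so I scaled its reading to their catalyst and took τ_L = 18.9 min, the tail time: the late time constant of the left-handed fraction left.

**Right clock.** The right-handed substrate stayed within two standard deviations of its charge through alder. Scaled likewise, I estimated the shortest time constant τ_R those readings allowed as 18.1 h, which gave a low estimate of the selectivity factor τ_R/τ_L, 57.5.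

**My reckoning.** With the clock stretched by catalyst, I set dawn at 50 min equal to alder at 34.6 min, and the tail from alder's last reading gave an estimate of 6.68% left-handed substrate. With the right-handed substrate taken at its charge, my estimate of the dawn excess came to 76.4%. For noon I reckoned 7.94 tail times beyond dawn, and an estimate of 0.00239% left-handed substrate.

**The forecast.** It chose noon, with 82% for dawn (70% to 92%), above my figure, and 99% for noon (93% to 100%): “the left-handed substrate should be gone”.

**The result.** The forecast held: noon ended higher, dawn at 79.4% and noon at >99.9%.

    reagent + catalyst + left-handed substrate → catalyst + left-handed product (k = 1.80 × 10⁵ L² mol⁻² min⁻¹)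
    catalyst + added ligand ⇌ idle complex, settled at all times (K = 1700 L mol⁻¹)
    left-handed product ⇌ right-handed product (k = 0.270 min⁻¹)
    gas ⇌ reagent, rate k4*(csat - [reagent]) (kL = 0.690 min⁻¹)
    reagent + catalyst + right-handed substrate → catalyst + right-handed product (k = 2500 L² mol⁻² min⁻¹)

**Clocks compared.** Just after the start of noon, the left-handed step used reagent 72 times as fast as the right-handed step, and at 21.3 min the half-life of the right-handed substrate by its step stood in noon at 19 h, long against τ_L. From dawn's 5.57% left-handed substrate at 50.0 min, τ_L carried the same charge to 1.14% at 80 min, and noon, read at that time, held 0.998%.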